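## Retrosynthetic overview

1. Testudinariol A ⇒ a C2-symmetric bis(α-oxanyl) dialdehyde; both cyclopentanols are closed last, in one operation, by a twofold intramolecular carbonyl-ene reaction.
2. ⇒ a bis(oxane) diketone whose (S)-lactate-derived CH(OBz)CH3 termini are reduced and cleaved to the formyl groups; both oxanes come from MEM ethers by SnCl4-induced vinylsilane-terminated cyclisation (the acetal CH2 becomes C6′).
3. ⇒ a two-directional boron anti-aldol between a (4Z,8Z)-bis(vinylsilane) C12 dialdehyde and an (S)-lactate-derived ketone; all stereochemistry is relayed from the lactate centre.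
4. ⇒ key step: double Johnson–Claisen [3,3]-sigmatropic rearrangement of a bis(α-silylvinyl carbinol) made from succinaldehyde; it forms both C3′–C4′ bonds and fixes both trisubstituted alkene geometries.
5. Ring order: two oxanes (one operation), then two cyclopentanes (one operation).

Assumption: an operation performed on both ends of a C2-symmetric intermediate in one flask counts as one step; labels used are C1–C5 for the cyclopentane (C1 carbinol, C2 isopropenyl-bearing, C5 oxane-bearing) and O1′, C2′–C6′ for the oxane (C2′ on C5, C5′ alkylidene carbon).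

## Route

Step 1
Reactants: 1 2,5-dimethoxytetrahydrofuran
Product: 2 succinaldehyde (butanedial)
Conditions: H2O, 90 °C, 2 h; MeOH/H2O distilled off, toluene azeotrope; used at once
Reagents that add atoms: water, O
Why: Hydrolysis of the cyclic bis-acetal, driven by removal of methanol, gives fresh monomeric dialdehyde that is used immediately because it oligomerises; no stereocentre is involved.

Step 2
Reactants: 2 succinaldehyde; 3 (1-bromovinyl)trimethylsilane
Product: 5 2,7-bis(trimethylsilyl)octa-1,7-diene-3,6-diol (dl/meso mixture), via vinyl Grignard reagent 4 (not isolated)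
Conditions: 3 (3 equiv), Mg, THF, reflux; then 2, THF, −78 → 0 °C; aq. NH4Cl
Reagents that add atoms: none
Why: Grignard 1,2-addition of the α-silylvinyl nucleophile to both formyl groups (excess reagent also opens the intermediate magnesium lactolate); the two carbinol centres form unselectively and are left as a mixture because both are erased in step 3.

Step 3
Reactants: 5 2,7-bis(trimethylsilyl)octa-1,7-diene-3,6-diol
Product: 7 diethyl (4Z,8Z)-4,9-bis(trimethylsilyl)dodeca-4,8-dienedioate, via bis(ketene acetal) 6 (not isolated)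
Conditions: MeC(OEt)3 (12 equiv), EtCO2H (0.1 equiv), 140 °C, EtOH distilled off
Reagents that add atoms: triethyl orthoacetate, CC(OCC)(OCC)OCC
Why: Double Johnson–Claisen (orthoester) [3,3]-sigmatropic rearrangement, in which each chair transition state keeps the CH2 chain on the carbinol carbon equatorial (axial would clash 1,3-diaxially with OEt), so the new CH2–CH2CO2Et bond ends up trans to that chain and silicon cis to it, giving the (4Z,8Z)-bis(vinylsilane) while the carbinol centres disappear.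

Step 4
Reactants: 7 diethyl (4Z,8Z)-4,9-bis(trimethylsilyl)dodeca-4,8-dienedioate
Product: 8 (4Z,8Z)-4,9-bis(trimethylsilyl)dodeca-4,8-dienedial
Conditions: iBu2AlH (2.1 equiv), CH2Cl2, −78 °C; MeOH, then aq. KNaC4H4O6
Reagents that add atoms: none
Why: Partial ester reduction, in which the tetrahedral aluminium hemiacetal is stable at −78 °C and collapses to the aldehyde only on work-up; the vinylsilanes are inert and no stereocentre is involved.

Step 5
Reactants: 9 ethyl (S)-lactate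
Product: 10 (S)-2-hydroxy-N-methoxy-N-methylpropanamide
Conditions: MeNH(OMe)·HCl, iPrMgCl (4 equiv), THF, −20 → 0 °C
Reagents that add atoms: N,O-dimethylhydroxylamine hydrochloride, CNOC.Cl
Why: Weinreb amide formation by aminolysis of the ester with the magnesium amide; the bought (S) centre is carried as its alkoxide and is not enolised.

Step 6
Reactants: 10 (S)-2-hydroxy-N-methoxy-N-methylpropanamide; 11 5-bromopent-1-ene
Product: 13 (S)-2-hydroxyoct-7-en-3-one, via pentenyl Grignard reagent 12 (not isolated)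
Conditions: 11 (3.2 equiv), Mg, THF; then 10, 0 °C → rt; aq. NH4Cl
Reagents that add atoms: none
Why: Weinreb ketone synthesis, in which the chelated tetrahedral intermediate prevents over-addition (one equivalent of Grignard reagent is consumed by the hydroxyl proton); the stereocentre is untouched.

Step 7
Reactants: 13 (S)-2-hydroxyoct-7-en-3-one
Product: 14 (S)-3-oxooct-7-en-2-yl benzoate
Conditions: Bz2O, DMAP (cat.), iPr2NEt, CH2Cl2, rt
Reagents that add atoms: benzoic anhydride, O=C(OC(=O)c1ccccc1)c1ccccc1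
Why: DMAP-catalysed O-acylation under mild base leaves the α-stereocentre intact and installs the benzoate that directs the aldol.

Step 8
Reactants: 14 (S)-3-oxooct-7-en-2-yl benzoate (2.6 equiv); 8 (4Z,8Z)-4,9-bis(trimethylsilyl)dodeca-4,8-dienedial
Product: 16 (2S,4R,5R,8Z,12Z,16R,17R,19S)-4,17-di(but-3-en-1-yl)-5,16-dihydroxy-3,18-dioxo-8,13-bis(trimethylsilyl)icosa-8,12-diene-2,19-diyl dibenzoate, via boron enolate 15 (not isolated)
Conditions: 14, (c-C6H11)2BCl, Me2NEt, Et2O, −78 → 0 °C; then 8, −78 → −20 °C, 16 h; MeOH, pH 7 buffer (NaH2PO4/Na2HPO4), 30% H2O2, 0 °C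
Reagents that add atoms: none
Why: Twofold Paterson lactate-ketone boron aldol, in which the (E)-enol borinate reacts through a chair Zimmerman–Traxler transition state (anti), and the (S)-benzoyloxy centre (its H eclipsing the enolate, benzoate carbonyl hydrogen-bonded to the formyl H) selects one enolate face, setting C5 and C2′ in each arm.

Step 9
Reactants: 16 bis(anti-aldol) adduct
Product: 17 (2S,4R,5R,8Z,12Z,16R,17R,19S)-4,17-di(but-3-en-1-yl)-5,16-bis[(2-methoxyethoxy)methoxy]-3,18-dioxo-8,13-bis(trimethylsilyl)icosa-8,12-diene-2,19-diyl dibenzoate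
Conditions: MEMCl (6 equiv), iPr2NEt (8 equiv), CH2Cl2, 0 °C → rt
Reagents that add atoms: 2-methoxyethoxymethyl chloride (MEMCl), COCCOCCl
Why: O-alkylation of the two secondary hydroxyls with the chloromethyl ether under a hindered amine base, which is too weak to cause retro-aldol or epimerisation; no stereocentre changes.

Step 10
Reactants: 17 bis(MEM ether)
Product: 19 (5Z,5'Z)-5,5'-(butane-1,4-diylidene)bis[(2R)-oxane] bearing on each C2 a (2S,4R)-2-(benzoyloxy)-3-oxooct-7-en-4-yl group, via bis(oxocarbenium) ion 18 (not isolated)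
Conditions: SnCl4 (6 equiv), CH2Cl2, −20 °C; aq. NaHCO3
Reagents that add atoms: none
Why: Acetal-initiated vinylsilane-terminated (Prins-type) cyclisation, in which the chelated MEM group ionises to C2′–O+=CH2, the vinylsilane attacks through its silicon-bearing carbon (six-membered ring) and loss of Me3Si from the β-silyl cation restores the alkene with retention, so the new C6′ is cis to the chain; the terminal alkenes are too weakly nucleophilic to compete and no stereocentre is created.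

Step 11
Reactants: 19 bis(oxane) diketone with but-3-enyl chains
Product: 20 (5Z,5'Z)-5,5'-(butane-1,4-diylidene)bis[(2R)-oxane] bearing on each C2 a (2S,4R)-2-(benzoyloxy)-8-methyl-3-oxonon-7-en-4-yl group
Conditions: 2-methylbut-2-ene/CH2Cl2 (1:1), second-generation Grubbs catalyst RuCl2(=CHPh)(PCy3)(H2IMes) (5 mol%), 40 °C
Reagents that add atoms: 2-methylbut-2-ene, CC=C(C)C
Why: Olefin cross-metathesis converts each monosubstituted terminal alkene into the isopropylidene terminus (propene lost) while the trisubstituted exocyclic alkenes are spectators; no stereocentre is involved.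

Step 12
Reactants: 20 bis(oxane) diketone dibenzoate
Product: 21 (5Z,5'Z)-5,5'-(butane-1,4-diylidene)bis[(2R)-oxane] bearing on each C2 a (2S,3RS,4S)-2,3-dihydroxy-8-methylnon-7-en-4-yl group
Conditions: LiBH4 (8 equiv), THF, −78 °C → rt
Reagents that add atoms: none
Why: Hydride reduction of both ketones and reductive removal of both benzoates gives the vicinal diols; the new carbinol centre is formed as a mixture, which is irrelevant because that carbon becomes the formyl carbon in step 13.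

Step 13
Reactants: 21 tetraol
Product: 22 (5Z,5'Z)-5,5'-(butane-1,4-diylidene)bis[(2R)-oxane] bearing on each C2 a (2R)-6-methyl-1-oxohept-5-en-2-yl group
Conditions: NaIO4 (4 equiv), MeOH/H2O (2:1), 0 °C → rt; crude product used at once
Reagents that add atoms: none
Why: Malaprade glycol cleavage under neutral conditions excises the lactate carbons as acetaldehyde and unmasks C1 as the aldehyde without epimerising the adjacent C5 centre.

Step 14
Reactants: 22 bis(oxane) dialdehyde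
Product: 23 testudinariol A
Conditions: MeAl(OAr)2 (Ar = 4-bromo-2,6-di-tert-butylphenyl; from Me3Al + 2 ArOH, 2.4 equiv), CH2Cl2, −78 → −40 °C; aq. NaHCO3
Reagents that add atoms: none
Why: Twofold intramolecular carbonyl-ene reaction, in which the bulky monodentate aluminium aryloxide binds only the formyl oxygen (no chelate to the ring oxygen), the concerted cis-fused transition state makes OH and isopropenyl cis at C1/C2, and the α-oxanyl group on C5 sits exo, trans to the O–Al bond, so C5 sets C1 (S) and C2 (R).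

## Compound list

1 | 2,5-dimethoxytetrahydrofuran (cis/trans mixture) | COC1CCC(OC)O1 | starting material
2 | succinaldehyde (butanedial) | O=CCCC=O | intermediate
3 | (1-bromovinyl)trimethylsilane | C=C(Br)[Si](C)(C)C | starting material
4 | [1-(trimethylsilyl)vinyl]magnesium bromide | C=C([Mg]Br)[Si](C)(C)C | intermediate
5 | 2,7-bis(trimethylsilyl)octa-1,7-diene-3,6-diol (dl/meso mixture) | C=C([Si](C)(C)C)C(O)CCC(O)C(=C)[Si](C)(C)C | intermediate
6 | 3,6-bis[(1-ethoxyvinyl)oxy]-2,7-bis(trimethylsilyl)octa-1,7-diene | C=C(OCC)OC(CCC(OC(=C)OCC)C(=C)[Si](C)(C)C)C(=C)[Si](C)(C)C | intermediate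
7 | diethyl (4Z,8Z)-4,9-bis(trimethylsilyl)dodeca-4,8-dienedioate | CCOC(=O)CC/C(=C/CC/C=C(/CCC(=O)OCC)[Si](C)(C)C)[Si](C)(C)C | intermediate
8 | (4Z,8Z)-4,9-bis(trimethylsilyl)dodeca-4,8-dienedial | O=CCC/C(=C/CC/C=C(/CCC=O)[Si](C)(C)C)[Si](C)(C)C | intermediate
9 | ethyl (S)-lactate | C[C@H](O)C(=O)OCC | starting material
10 | (S)-2-hydroxy-N-methoxy-N-methylpropanamide | C[C@H](O)C(=O)N(C)OC | intermediate
11 | 5-bromopent-1-ene | C=CCCCBr | starting material
12 | pent-4-en-1-ylmagnesium bromide | C=CCCC[Mg]Br | intermediate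
13 | (S)-2-hydroxyoct-7-en-3-one | C[C@H](O)C(=O)CCCC=C | intermediate
14 | (S)-3-oxooct-7-en-2-yl benzoate | C[C@H](OC(=O)c1ccccc1)C(=O)CCCC=C | intermediate
15 | (2S,3E)-3-[(dicyclohexylboranyl)oxy]octa-3,7-dien-2-yl benzoate | C[C@H](OC(=O)c1ccccc1)/C(OB(C1CCCCC1)C1CCCCC1)=C\CCC=C | intermediate
16 | (2S,4R,5R,8Z,12Z,16R,17R,19S)-4,17-di(but-3-en-1-yl)-5,16-dihydroxy-3,18-dioxo-8,13-bis(trimethylsilyl)icosa-8,12-diene-2,19-diyl dibenzoate | C[C@H](OC(=O)c1ccccc1)C(=O)[C@H](CCC=C)[C@H](O)CC/C(=C/CC/C=C(/CC[C@@H](O)[C@@H](CCC=C)C(=O)[C@H](C)OC(=O)c1ccccc1)[Si](C)(C)C)[Si](C)(C)C | intermediate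
17 | 5,16-bis[(2-methoxyethoxy)methyl] ether of 16 | C[C@H](OC(=O)c1ccccc1)C(=O)[C@H](CCC=C)[C@H](OCOCCOC)CC/C(=C/CC/C=C(/CC[C@@H](OCOCCOC)[C@@H](CCC=C)C(=O)[C@H](C)OC(=O)c1ccccc1)[Si](C)(C)C)[Si](C)(C)C | intermediate
18 | bis(oxocarbenium) ion from 17 (each C–O–CH2–OCH2CH2OCH3 ionised to C–O+=CH2) | C[C@H](OC(=O)c1ccccc1)C(=O)[C@H](CCC=C)[C@H]([O+]=C)CC/C(=C/CC/C=C(/CC[C@@H]([O+]=C)[C@@H](CCC=C)C(=O)[C@H](C)OC(=O)c1ccccc1)[Si](C)(C)C)[Si](C)(C)C | intermediate
19 | (5Z,5'Z)-5,5'-(butane-1,4-diylidene)bis[(2R)-oxane], each C2 bearing (2S,4R)-2-(benzoyloxy)-3-oxooct-7-en-4-yl | C[C@H](OC(=O)c1ccccc1)C(=O)[C@H](CCC=C)[C@H]1CC/C(=C/CC/C=C2/CC[C@H]([C@@H](CCC=C)C(=O)[C@H](C)OC(=O)c3ccccc3)OC2)CO1 | intermediate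
20 | (5Z,5'Z)-5,5'-(butane-1,4-diylidene)bis[(2R)-oxane], each C2 bearing (2S,4R)-2-(benzoyloxy)-8-methyl-3-oxonon-7-en-4-yl | C[C@H](OC(=O)c1ccccc1)C(=O)[C@H](CCC=C(C)C)[C@H]1CC/C(=C/CC/C=C2/CC[C@H]([C@@H](CCC=C(C)C)C(=O)[C@H](C)OC(=O)c3ccccc3)OC2)CO1 | intermediate
21 | (5Z,5'Z)-5,5'-(butane-1,4-diylidene)bis[(2R)-oxane], each C2 bearing (2S,3RS,4S)-2,3-dihydroxy-8-methylnon-7-en-4-yl | C[C@H](O)C(O)[C@H](CCC=C(C)C)[C@H]1CC/C(=C/CC/C=C2/CC[C@H]([C@@H](CCC=C(C)C)C(O)[C@H](C)O)OC2)CO1 | intermediate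
22 | (5Z,5'Z)-5,5'-(butane-1,4-diylidene)bis[(2R)-oxane], each C2 bearing (2R)-6-methyl-1-oxohept-5-en-2-yl | O=C[C@H](CCC=C(C)C)[C@H]1CC/C(=C/CC/C=C2/CC[C@H]([C@@H](CCC=C(C)C)C=O)OC2)CO1 | intermediate
23 | testudinariol A | C=C(C)[C@H]1CC[C@H]([C@H]2CC/C(=C/CC/C=C3/CC[C@H]([C@H]4CC[C@H](C(=C)C)[C@@H]4O)OC3)CO2)[C@H]1O | target

## Step count and risks

Total steps: 14. Longest linear sequence: 11 (steps 1–4 and 8–14, from 1); the ketone branch 9 → 14 is three steps.

The three steps most likely to fail: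

Step 3 (double orthoester Claisen). The silyl group on the central allyl carbon may erode the equatorial preference and give E/Z mixtures at 140 °C, and acid plus heat may cause Peterson-type loss of the β-silyl carbinol. The fallback replaces the acid-catalysed orthoester variant by the ester-enolate (Ireland) variant, run at or below 40 °C on a different substrate. It sets out from 5: acetylation (Ac2O, pyridine, DMAP) gives 2,7-bis(trimethylsilyl)octa-1,7-diene-3,6-diyl diacetate F1. LiN(iPr)2 and Me3SiCl (THF, −78 → 25 °C) convert it into 3,6-bis({1-[(trimethylsilyl)oxy]vinyl}oxy)-2,7-bis(trimethylsilyl)octa-1,7-diene F2, which rearranges at 25–40 °C. Aqueous work-up gives (4Z,8Z)-4,9-bis(trimethylsilyl)dodeca-4,8-dienedioic acid F3, and esterification (EtI, K2CO3, DMF) comes back to the route at 7.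

Step 10 (twofold acetal-initiated vinylsilane cyclisation). SnCl4 may be sequestered by the α-benzoyloxy ketones or simply cleave the MEM ethers. The fallback builds C6′ into the core as an oxygenated carbon and closes the oxanes by O-alkylation. It sets out from 2:
- The vinyllithium [1-({[tert-butyl(dimethyl)silyl]oxy}methyl)vinyl]lithium F4, made from commercial (2-bromoallyloxy)(tert-butyl)dimethylsilane and t-BuLi (Et2O, −78 °C), adds twice to 2 to give 2,7-bis({[tert-butyl(dimethyl)silyl]oxy}methyl)octa-1,7-diene-3,6-diol F5.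
- The conditions of step 3 lead through 3,6-bis[(1-ethoxyvinyl)oxy]-2,7-bis({[tert-butyl(dimethyl)silyl]oxy}methyl)octa-1,7-diene F6 to diethyl (4Z,8Z)-4,9-bis({[tert-butyl(dimethyl)silyl]oxy}methyl)dodeca-4,8-dienedioate F7 (an ordinary 2-alkyl Claisen case, chain cis to CH2OSi).
- iBu2AlH at −78 °C gives (4Z,8Z)-4,9-bis({[tert-butyl(dimethyl)silyl]oxy}methyl)dodeca-4,8-dienedial F8.
- The aldol of step 8 with enolate 15 gives (2S,4R,5R,8Z,12Z,16R,17R,19S)-4,17-di(but-3-en-1-yl)-8,13-bis({[tert-butyl(dimethyl)silyl]oxy}methyl)-5,16-dihydroxy-3,18-dioxoicosa-8,12-diene-2,19-diyl dibenzoate F9.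
- HF·pyridine frees the primary allylic alcohols to give the 8,13-bis(hydroxymethyl) tetraol F10.
- Twofold intramolecular Mitsunobu etherification (PPh3, DIAD) activates only the primary allylic hydroxyl; the C2′ hydroxyl attacks with retention at C2′ and the alkene is untouched. This closes both oxanes and comes back to the route at 19.

Step 14 (twofold ene reaction on the α-oxanyl dialdehyde). The rigid β-oxygenated ring next to the formyl group may lower the C1/C5 selectivity, or the β-alkoxy aldehyde may decompose. The fallback inverts the ring order: cyclopentanols first on an acyclic β-alkoxy aldehyde, oxanes last. It sets out from 17: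
- Cross-metathesis as in step 11 gives the 4,17-bis(4-methylpent-3-en-1-yl) analogue of 17 F11.
- LiBH4 gives the bis(2,3-diol) F12 and NaIO4 the bis(β-MEM-oxy) dialdehyde F13.
- The ene reaction with the same aluminium reagent gives the bis(cyclopentanol) bis(MEM ether) bis(vinylsilane) F14.
- Ac2O/DMAP/pyridine gives its diacetate F15, so that the C1 hydroxyl cannot enter a Prins reaction with the neighbouring isopropenyl group.
- SnCl4 as in step 10 cyclises through the bis(oxocarbenium) ion F16 to testudinariol A diacetate F17.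
- K2CO3 in MeOH removes the acetates and comes back to the route at 23.

Further compounds

F1 | step 3 | 2,7-bis(trimethylsilyl)octa-1,7-diene-3,6-diyl diacetate | CC(=O)OC(CCC(OC(C)=O)C(=C)[Si](C)(C)C)C(=C)[Si](C)(C)C
F2 | step 3 | 3,6-bis({1-[(trimethylsilyl)oxy]vinyl}oxy)-2,7-bis(trimethylsilyl)octa-1,7-diene | C=C(O[Si](C)(C)C)OC(CCC(OC(=C)O[Si](C)(C)C)C(=C)[Si](C)(C)C)C(=C)[Si](C)(C)C
F3 | step 3 | (4Z,8Z)-4,9-bis(trimethylsilyl)dodeca-4,8-dienedioic acid | OC(=O)CC/C(=C/CC/C=C(/CCC(O)=O)[Si](C)(C)C)[Si](C)(C)C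
F4 | step 10 | [1-({[tert-butyl(dimethyl)silyl]oxy}methyl)vinyl]lithium | [Li]C(=C)CO[Si](C)(C)C(C)(C)C
F5 | step 10 | 2,7-bis({[tert-butyl(dimethyl)silyl]oxy}methyl)octa-1,7-diene-3,6-diol | C=C(CO[Si](C)(C)C(C)(C)C)C(O)CCC(O)C(=C)CO[Si](C)(C)C(C)(C)C
F6 | step 10 | 3,6-bis[(1-ethoxyvinyl)oxy]-2,7-bis({[tert-butyl(dimethyl)silyl]oxy}methyl)octa-1,7-diene | C=C(OCC)OC(CCC(OC(=C)OCC)C(=C)CO[Si](C)(C)C(C)(C)C)C(=C)CO[Si](C)(C)C(C)(C)C
F7 | step 10 | diethyl (4Z,8Z)-4,9-bis({[tert-butyl(dimethyl)silyl]oxy}methyl)dodeca-4,8-dienedioate | CCOC(=O)CC/C(=C/CC/C=C(/CCC(=O)OCC)CO[Si](C)(C)C(C)(C)C)CO[Si](C)(C)C(C)(C)C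
F8 | step 10 | (4Z,8Z)-4,9-bis({[tert-butyl(dimethyl)silyl]oxy}methyl)dodeca-4,8-dienedial | O=CCC/C(=C/CC/C=C(/CCC=O)CO[Si](C)(C)C(C)(C)C)CO[Si](C)(C)C(C)(C)C
F9 | step 10 | (2S,4R,5R,8Z,12Z,16R,17R,19S)-4,17-di(but-3-en-1-yl)-8,13-bis({[tert-butyl(dimethyl)silyl]oxy}methyl)-5,16-dihydroxy-3,18-dioxoicosa-8,12-diene-2,19-diyl dibenzoate | C[C@H](OC(=O)c1ccccc1)C(=O)[C@H](CCC=C)[C@H](O)CC/C(=C/CC/C=C(/CC[C@@H](O)[C@@H](CCC=C)C(=O)[C@H](C)OC(=O)c1ccccc1)CO[Si](C)(C)C(C)(C)C)CO[Si](C)(C)C(C)(C)C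
F10 | step 10 | (2S,4R,5R,8Z,12Z,16R,17R,19S)-4,17-di(but-3-en-1-yl)-5,16-dihydroxy-8,13-bis(hydroxymethyl)-3,18-dioxoicosa-8,12-diene-2,19-diyl dibenzoate | C[C@H](OC(=O)c1ccccc1)C(=O)[C@H](CCC=C)[C@H](O)CC/C(=C/CC/C=C(/CC[C@@H](O)[C@@H](CCC=C)C(=O)[C@H](C)OC(=O)c1ccccc1)CO)CO
F11 | step 14 | 4,17-bis(4-methylpent-3-en-1-yl) analogue of 17 | C[C@H](OC(=O)c1ccccc1)C(=O)[C@H](CCC=C(C)C)[C@H](OCOCCOC)CC/C(=C/CC/C=C(/CC[C@@H](OCOCCOC)[C@@H](CCC=C(C)C)C(=O)[C@H](C)OC(=O)c1ccccc1)[Si](C)(C)C)[Si](C)(C)C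
F12 | step 14 | bis(2,3-diol) from F11 (ketones reduced, benzoates removed) | C[C@H](O)C(O)[C@H](CCC=C(C)C)[C@H](OCOCCOC)CC/C(=C/CC/C=C(/CC[C@@H](OCOCCOC)[C@@H](CCC=C(C)C)C(O)[C@H](C)O)[Si](C)(C)C)[Si](C)(C)C
F13 | step 14 | (4Z,8Z)-4,9-bis(trimethylsilyl)dodeca-4,8-diene bearing at each end (R)-CH(OMEM)–(R)-CH(CHO)CH2CH2CH=C(CH3)2 | O=C[C@H](CCC=C(C)C)[C@H](OCOCCOC)CC/C(=C/CC/C=C(/CC[C@@H](OCOCCOC)[C@@H](CCC=C(C)C)C=O)[Si](C)(C)C)[Si](C)(C)C
F14 | step 14 | bis(cyclopentanol) bis(MEM ether) bis(vinylsilane) (ene product of F13) | C=C(C)[C@H]1CC[C@H]([C@H](OCOCCOC)CC/C(=C/CC/C=C(/CC[C@@H](OCOCCOC)[C@H]2CC[C@H](C(=C)C)[C@@H]2O)[Si](C)(C)C)[Si](C)(C)C)[C@H]1O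
F15 | step 14 | diacetate of F14 | C=C(C)[C@H]1CC[C@H]([C@H](OCOCCOC)CC/C(=C/CC/C=C(/CC[C@@H](OCOCCOC)[C@H]2CC[C@H](C(=C)C)[C@@H]2OC(C)=O)[Si](C)(C)C)[Si](C)(C)C)[C@H]1OC(C)=O
F16 | step 14 | bis(oxocarbenium) ion from F15 | C=C(C)[C@H]1CC[C@H]([C@H]([O+]=C)CC/C(=C/CC/C=C(/CC[C@@H]([O+]=C)[C@H]2CC[C@H](C(=C)C)[C@@H]2OC(C)=O)[Si](C)(C)C)[Si](C)(C)C)[C@H]1OC(C)=O
F17 | step 14 | testudinariol A diacetate | C=C(C)[C@H]1CC[C@H]([C@H]2CC/C(=C/CC/C=C3/CC[C@H]([C@H]4CC[C@H](C(=C)C)[C@@H]4OC(C)=O)OC3)CO2)[C@H]1OC(C)=O
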